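Amounts in Friday's flask read steady within their scatter from 1.00 min, with J and G both left standing, while Thursday's J reads 0 % at 2.00 min. The suspected steps are J + Z → D + X, Z + D → G + X and D → Q.

| flask | J | Z | remark | time |
|---|---|---|---|---|
| Friday's | 1 mM | 0.66 mM | run made earlier |  |
| Thursday's | 1 mM | 2.7 mM | run made earlier |  |
| violet | 1.0 mM | 0.500 mM |  | 10 min |
| amber | 1.0 mM | 1.00 mM |  | 10 min |
| grey | 1.0 mM | 2.00 mM |  | 10 min |

| run | time / min | G / % | J / % |
|---|---|---|---|
| Friday's | 0.500 | 19.3 | 58.3 |
| Friday's | 1.00 | 21.4 | 54.9 |
| Friday's | 2.00 | 21.2 | 55.0 |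
| Friday's | 4.00 | 22.7 | 54.6 |
| Friday's | 8.00 | 22.8 | 56.1 |
| Thursday's | 0.500 | 89.1 | 4.4 |
| Thursday's | 1.00 | 95.7 | 0.2 |
| Thursday's | 2.00 | 97.1 | 0 |
| Thursday's | 4.00 | 95.5 | 0.3 |
| Thursday's | 8.00 | 96.2 | 0 |

(scatter of a reading: 1 percentage point)

- on the list of suspects stand: Z + D -> G + X; J + Z -> D + X; D -> Q
- "hardly changes" means that all values lie within two and a half points (for a concentration: within two and a half percent of the largest)

- amount of G at the end, in percent of the J charged for violet, amber, grey, in this order
- the shape of the row from first to last (falls all the way / hardly changes / falls, then rises / rises all the way / rises, then falls)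

This reckoning keeps a ledger of Z, the limiting reagent on Friday.

1. Each J lost costs one Z, and each G costs a second. Call L the J lost and q the leak, meaning J lost that never appears as G. Then L = G + q, and the Z spent is 2G + q.

2. Friday's plateau means are G 22.0 % and J 55.2 %. So L + G comes to 0.669 mM against 0.66 mM charged, and the books close with a leak of 0.228 mM.

3. Carrying that leak over and setting Z spent equal to Z charged, G = (Z charged − q)/2, which gives 13.6 % in violet and 38.6 % in amber.

4. Grey's books ask for L of 1.11 mM, more than the 1.0 mM of J charged. So this reckoning has J, not Z, end first in grey, with G = J charged − q, and the Z left equals q.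

5. While Z lasts, D splits between the two exits, with Q per G equal to κ/Z. Here κ, the leak constant, is the rate constant of D → Q over that of Z + D → G + X. With about two Z spent per G, q = (κ/2) ln(Z charged/Z left). Thursday's plateau gives a leak of 0.0387 mM with 0.739 mM of Z left, so the reading is κ = 0.0598 mM.

6. For grey, starting from Thursday's leak and feeding each answer back as the Z left, q runs 0.118 mM, 0.0846 mM, 0.0946 mM, 0.0912 mM. G is then 90.9 %, and the row rises from first to last.

The forecast gives 14 %, 38 %, 88 %, rises all the way, its grey standing below this reckoning's, and of grey it says “Z gets scarce at the end and D leaks to Q”.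

The flask gives 14.2 %, 38.7 %, 90.7 %: rises all the way.

    Z + D → G + X (k = 229 /M/s)
    J + Z → D + X (k = 84.1 /M/s)
    D → Q (k = 0.0135 /s)

Grey falls short of full yield chiefly through D → Q: without that step its G stands at 98.8 % instead of 90.7 %. The Z left in grey after 10.0 min is 0.0938 mM, and with it κ gives a leak of 0.0915 mM, while the flask holds Q at 9.29 % of the J charged. In violet at 0.102 min, D goes to Q at 0.21 of its rate to G, so κ puts Z there at about 0.285 mM.

(The runs were generated by integration with made-up constants; scatter was added.)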